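**Retrosynthetic overview**
Numbering: labdane numbering is used for all fragments. Ring A = C1–C5/C10, ring B = C5–C10, C20 = CH3 on C10, C17 = CH2OH carbon on C8, side chain C11–C16, ester oxygen on C15. The target belongs to the ent series (5R,9S,10R; 13E).
Enabling feature: in ring B the segment C10 (quaternary, methyl-bearing)–C9–C8(C17)=C7 is, at the C17-aldehyde level, the retron of a conjugate addition/aldol condensation on a linear enal OHC(17)–C8H=C9H–R. C7 is tied to C10 through C6–C5, so one γ,δ-unsaturated aldehyde can supply both C10 and C7. Its exocyclic C10=C20 alkene becomes the tertiary C10 radical and, after H-atom uptake, the angular methyl group.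
Disconnections: (a) final Si–O cleavage and CHO→CH2OH at C17. (b) C9–C10 and C7–C8 of ring B, made together in one iron-hydride radical–polar crossover annulation of a ring-A aldehyde with the complete C8–C17/acyl enal. (c) The enal comes from geraniol plus a protected C32 acid, with the prenyl end exchanged for CH=CH–CHO by cross metathesis; the acid is C16 + C16.
The ring-A aldehyde has one stereocentre (C5). It comes from a single catalytic event (CBS reduction, C1–OH), relayed by a suprafacial Johnson–Claisen rearrangement. Allylsilane protodesilylation then places the alkene exocyclic.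
Ring order: ring A is bought (4,4-dimethylcyclohexenone) and ring B is closed last. C5 controls C10 and C9 (and the transient C8 and C7) in that one event.

Key step: step 12

Assumption: the acyl residue is read as 32-hydroxydotriacontanoyl (C=O plus 31 CH2), and the C7/C8 configuration drawn for 19 and 20 is the expected diequatorial one, which step 13 erases.

**Step 1**
Reactants: 1 4,4-dimethylcyclohex-2-en-1-one
Product: 2 2-iodo-4,4-dimethylcyclohex-2-en-1-one
Conditions: I2, pyridine/CH2Cl2, 0 °C to rt
Reagents that add atoms: iodine, II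
Why: α-Iodination of an enone (conjugate addition of pyridine, iodination of the enolate, E1cB loss of pyridine) is standard for cyclohexenones, including 4,4-disubstituted ones, and creates no stereocentre.

**Step 2**
Reactants: 2 2-iodo-4,4-dimethylcyclohex-2-en-1-one
Product: 3 (1S)-2-iodo-4,4-dimethylcyclohex-2-en-1-ol
Conditions: (R)-Me-CBS (10 mol%), BH3·SMe2, THF, −20 °C; aq. work-up
Reagents that add atoms: none
Why: In this Corey–Bakshi–Shibata reduction the iodoalkenyl flank acts as the large and the CH2 flank as the small ketone substituent, so the (R)-oxazaborolidine should deliver hydride to one face and set C1 as S, the only stereocentre made by catalysis.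

**Step 3**
Reactants: 3 (1S)-2-iodo-4,4-dimethylcyclohex-2-en-1-ol
Product: 4 (1S)-4,4-dimethyl-2-[(trimethylsilyl)methyl]cyclohex-2-en-1-ol
Conditions: Me3SiCH2MgCl (2.5 equiv), Pd(PPh3)4 (5 mol%), THF, 0 to 50 °C
Reagents that add atoms: (trimethylsilyl)methylmagnesium chloride, C[Si](C)(C)C[Mg]Cl
Why: Kumada–Corriu coupling of an alkenyl iodide with Me3SiCH2MgCl is the standard entry to allylsilanes; the first equivalent only deprotonates the alcohol, and the carbinol centre is untouched.

**Step 4**
Reactants: 4 (1S)-4,4-dimethyl-2-[(trimethylsilyl)methyl]cyclohex-2-en-1-ol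
Product: 6 ethyl 2-[(1R)-6,6-dimethyl-2-[(trimethylsilyl)methyl]cyclohex-2-en-1-yl]acetate, via mixed ketene acetal 5 (not isolated)
Conditions: MeC(OEt)3, EtCO2H (cat.), xylene, 140 °C, EtOH distilled off
Reagents that add atoms: triethyl orthoacetate, CCOC(C)(OCC)OCC
Why: In this Johnson–Claisen rearrangement ketene acetal 5 rearranges suprafacially, so the new C5–C6 bond forms on the ring face that carried the C1–O bond (S at C1 becomes R at C5, 1,3-chirality transfer), and the weak acid should leave the allylsilane intact.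

**Step 5**
Reactants: 6 ethyl 2-[(1R)-6,6-dimethyl-2-[(trimethylsilyl)methyl]cyclohex-2-en-1-yl]acetate
Product: 7 ethyl 2-[(1R)-2,2-dimethyl-6-methylidenecyclohexyl]acetate
Conditions: CF3CO2H (2 equiv), CH2Cl2, −20 °C; aq. NaHCO3
Reagents that add atoms: none
Why: In this SE2′ protodesilylation of an allylsilane the proton adds to C1 and the β-silyl cation at C10 loses silicon, which moves the double bond regiospecifically to the exocyclic C10=C20 position without touching C5.

**Step 6**
Reactants: 7 ethyl 2-[(1R)-2,2-dimethyl-6-methylidenecyclohexyl]acetate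
Product: 8 2-[(1R)-2,2-dimethyl-6-methylidenecyclohexyl]acetaldehyde
Conditions: DIBAL-H (1.05 equiv), toluene, −78 °C; Rochelle salt
Reagents that add atoms: none
Why: Partial ester reduction with DIBAL-H at low temperature stops at the aluminium hemiacetal, which gives the aldehyde on work-up, and C5 is β to the carbonyl group and cannot epimerise.

**Step 7**
Reactants: 9 hexadecane-1,16-diol
Product: 10 16-bromohexadecan-1-ol
Conditions: 48% aq. HBr (1.1 equiv), toluene, reflux
Reagents that add atoms: hydrogen bromide, Br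
Why: Monobromination (SN2) of a symmetrical α,ω-diol in the two-phase HBr/toluene system is biased towards the bromo alcohol, which is withdrawn into the organic phase; no stereocentre is involved.

**Step 8**
Reactants: 10 16-bromohexadecan-1-ol
Product: 11 [(16-bromohexadecyl)oxy](tert-butyl)diphenylsilane
Conditions: TBDPSCl, imidazole, CH2Cl2/DMF, rt
Reagents that add atoms: tert-butyl(chloro)diphenylsilane, CC(C)(C)[Si](Cl)(c1ccccc1)c1ccccc1
Why: This is a standard imidazole-promoted silylation of a primary alcohol, and TBDPS is chosen because it should survive Grignard formation, acidic work-up, metathesis, iron/silane, MsCl/Et3N and Luche conditions.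

**Step 9**
Reactants: 11 [(16-bromohexadecyl)oxy](tert-butyl)diphenylsilane; 12 16-bromohexadecanoic acid
Product: 15 32-[(tert-butyldiphenylsilyl)oxy]dotriacontanoic acid, via Grignard reagent 13 (not isolated), via chloromagnesium carboxylate 14 (not isolated)
Conditions: (a) 11, Mg, THF, 50 °C; (b) 12, MeMgCl (1.0 equiv), THF, −20 °C; (c) a into b, Li2CuCl4 (3 mol%), −20 °C to rt; 1 M HCl
Reagents that add atoms: none
Why: Copper-catalysed sp3–sp3 cross-coupling of a primary alkyl Grignard reagent with the halomagnesium salt of an ω-bromo acid is a known way to lengthen fatty acids and joins C16 to C16 without redox adjustment.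

**Step 10**
Reactants: 15 32-[(tert-butyldiphenylsilyl)oxy]dotriacontanoic acid; 16 geraniol
Product: 17 geranyl 32-[(tert-butyldiphenylsilyl)oxy]dotriacontanoate
Conditions: EDC·HCl, DMAP, CH2Cl2, rt
Reagents that add atoms: none
Why: Steglich-type esterification acylates the primary allylic alcohol under near-neutral conditions that neither ionise nor isomerise the bought E-allylic system (the future C13=C14).

**Step 11**
Reactants: 17 geranyl 32-[(tert-butyldiphenylsilyl)oxy]dotriacontanoate
Product: 18 (2E,6E)-3-methyl-8-oxoocta-2,6-dien-1-yl 32-[(tert-butyldiphenylsilyl)oxy]dotriacontanoate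
Conditions: (E)-crotonaldehyde (8 equiv), Hoveyda–Grubbs II (5 mol%), CH2Cl2, 40 °C
Reagents that add atoms: (E)-crotonaldehyde, C/C=C/C=O
Why: Olefin cross metathesis of prenyl-type gem-dimethyl termini of terpenoids with enals is known; the inner trisubstituted allylic-ester alkene is too hindered to react, and the new C8=C9 enal should form E under thermodynamic control.

**Step 12**
Reactants: 8 2-[(1R)-2,2-dimethyl-6-methylidenecyclohexyl]acetaldehyde; 18 (2E,6E)-3-methyl-8-oxoocta-2,6-dien-1-yl 32-[(tert-butyldiphenylsilyl)oxy]dotriacontanoate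
Product: 19 (5R,7R,8R,9R,10S,13E)-7-hydroxy-17-oxolabd-13-en-15-yl 32-[(tert-butyldiphenylsilyl)oxy]dotriacontanoate (trans-decalin; 7-OH, 8-CHO and the C9 chain equatorial)
Conditions: 8 (1.5 equiv), 18 (1.0 equiv), Fe(acac)3 (20 mol%), PhSi(Oi-Pr)H2 (2 equiv), 1,2-DCE/i-PrOH 10:1, 0 °C to rt, Ar
Reagents that add atoms: none
Why: An iron(III) hydride made from Fe(acac)3 and the silane transfers H• to the CH2 end (C20) of the exocyclic alkene of 8 (MHAT), the tertiary C10 radical adds to C9, the β-carbon of enal 18 (Giese addition), Fe(II) reduces the α-formyl radical to the C8=C17 iron enolate (radical–polar crossover), and this enolate attacks the C7 aldehyde, so that C9–C10 and C7–C8 are made in one operation and C20 becomes the angular methyl group. The closest known reaction type is the iron-catalysed radical–polar crossover annulation of γ,δ-unsaturated aldehydes with α,β-unsaturated carbonyl compounds, an outgrowth of reductive olefin coupling. Ring B is the only ring closed: its first bond is intermolecular and the closure is a 6-(enolexo)-exo-trig aldol through a chair. C10 is controlled by C5 and C4: with the C5 arm equatorial, the face of the planar radical syn to the axial C4 methyl group is blocked, the enal is taken up on the H-5 face, and C9 becomes equatorial and C20 axial, i.e. the trans-decalin. C9 is set in the same bond formation: in the staggered transition state H-9 lies under ring A, the sp3 carbon C11 takes the open sector between C20 and C1, and C8, tilted away along the attack trajectory, takes the sector next to C6, which is also the only rotamer from which the enolate reaches C7 with the side chain equatorial, while C8 and C7 (expected diequatorial) are erased in step 13. The step needs HAT at the 1,1-disubstituted C10=C20 alkene only, secured because C13=C14 is trisubstituted and deactivated by its allylic acyloxy group, and it needs the C8 rather than the C6 enolate, secured because the enolate arises regiospecifically by reduction of the adduct radical and not by deprotonation.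

**Step 13**
Reactants: 19 (5R,7R,8R,9R,10S,13E)-7-hydroxy-17-oxolabd-13-en-15-yl 32-[(tert-butyldiphenylsilyl)oxy]dotriacontanoate
Product: 21 (5R,9S,10R,13E)-17-oxolabda-7,13-dien-15-yl 32-[(tert-butyldiphenylsilyl)oxy]dotriacontanoate, via C7 mesylate 20 (not isolated)
Conditions: MsCl (1.5 equiv), Et3N (4 equiv), CH2Cl2, 0 °C to rt
Reagents that add atoms: none
Why: Mesylation followed by E1cB elimination through the C8 enolate (the end of an aldol condensation) gives the conjugated C7=C8 enal whatever the C7/C8 configuration, and H-9 sits on a cross-conjugated position and is not acidic, so C9 is retained.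

**Step 14**
Reactants: 21 (5R,9S,10R,13E)-17-oxolabda-7,13-dien-15-yl 32-[(tert-butyldiphenylsilyl)oxy]dotriacontanoate
Product: 22 (5R,9S,10R,13E)-17-hydroxylabda-7,13-dien-15-yl 32-[(tert-butyldiphenylsilyl)oxy]dotriacontanoate
Conditions: NaBH4, CeCl3·7H2O, THF/MeOH, 0 °C
Reagents that add atoms: none
Why: Luche reduction is 1,2-selective for the enal and leaves the alkyl ester, silyl ether and alkenes alone, so keeping C17 at the aldehyde level until now is what distinguishes it from C15; no stereocentre is formed.

**Step 15**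
Reactants: 22 (5R,9S,10R,13E)-17-hydroxylabda-7,13-dien-15-yl 32-[(tert-butyldiphenylsilyl)oxy]dotriacontanoate
Product: 23 (5R,9S,10R,13E)-17-hydroxylabda-7,13-dien-15-yl 32-hydroxydotriacontanoate (target)
Conditions: HF·pyridine, THF/pyridine, 0 °C to rt
Reagents that add atoms: none
Why: Fluoride-mediated desilylation under buffered conditions cleaves only the Si–O bond, and the ester cannot migrate because both free hydroxyl groups are remote from it.

**Compound list**
1 | 4,4-dimethylcyclohex-2-en-1-one | CC1(C)CCC(=O)C=C1 | starting material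
2 | 2-iodo-4,4-dimethylcyclohex-2-en-1-one | CC1(C)CCC(=O)C(I)=C1 | intermediate
3 | (1S)-2-iodo-4,4-dimethylcyclohex-2-en-1-ol | O[C@H]1CCC(C)(C)C=C1I | intermediate
4 | (1S)-4,4-dimethyl-2-[(trimethylsilyl)methyl]cyclohex-2-en-1-ol | O[C@H]1CCC(C)(C)C=C1C[Si](C)(C)C | intermediate
5 | mixed ketene acetal of 4 (1-ethoxyvinyl ether, not isolated) | C=C(OCC)O[C@H]1CCC(C)(C)C=C1C[Si](C)(C)C | intermediate
6 | ethyl 2-[(1R)-6,6-dimethyl-2-[(trimethylsilyl)methyl]cyclohex-2-en-1-yl]acetate | CCOC(=O)C[C@@H]1C(C)(C)CCC=C1C[Si](C)(C)C | intermediate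
7 | ethyl 2-[(1R)-2,2-dimethyl-6-methylidenecyclohexyl]acetate | CCOC(=O)C[C@@H]1C(C)(C)CCCC1=C | intermediate
8 | 2-[(1R)-2,2-dimethyl-6-methylidenecyclohexyl]acetaldehyde | O=CC[C@@H]1C(C)(C)CCCC1=C | intermediate
9 | hexadecane-1,16-diol | OCCCCCCCCCCCCCCCCO | starting material
10 | 16-bromohexadecan-1-ol | OCCCCCCCCCCCCCCCCBr | intermediate
11 | [(16-bromohexadecyl)oxy](tert-butyl)diphenylsilane | CC(C)(C)[Si](OCCCCCCCCCCCCCCCCBr)(c1ccccc1)c1ccccc1 | intermediate
12 | 16-bromohexadecanoic acid | OC(=O)CCCCCCCCCCCCCCCBr | starting material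
13 | 16-[(tert-butyldiphenylsilyl)oxy]hexadecylmagnesium bromide (not isolated) | CC(C)(C)[Si](OCCCCCCCCCCCCCCCC[Mg]Br)(c1ccccc1)c1ccccc1 | intermediate
14 | chloromagnesium 16-bromohexadecanoate (not isolated) | [O-]C(=O)CCCCCCCCCCCCCCCBr.[Mg+2].[Cl-] | intermediate
15 | 32-[(tert-butyldiphenylsilyl)oxy]dotriacontanoic acid | OC(=O)CCCCCCCCCCCCCCCCCCCCCCCCCCCCCCCO[Si](c1ccccc1)(c1ccccc1)C(C)(C)C | intermediate
16 | geraniol, (2E)-3,7-dimethylocta-2,6-dien-1-ol | C/C(=C\CO)CCC=C(C)C | starting material
17 | geranyl 32-[(tert-butyldiphenylsilyl)oxy]dotriacontanoate | C/C(=C\COC(=O)CCCCCCCCCCCCCCCCCCCCCCCCCCCCCCCO[Si](c1ccccc1)(c1ccccc1)C(C)(C)C)CCC=C(C)C | intermediate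
18 | (2E,6E)-3-methyl-8-oxoocta-2,6-dien-1-yl 32-[(tert-butyldiphenylsilyl)oxy]dotriacontanoate | C/C(=C\COC(=O)CCCCCCCCCCCCCCCCCCCCCCCCCCCCCCCO[Si](c1ccccc1)(c1ccccc1)C(C)(C)C)CC/C=C/C=O | intermediate
19 | (5R,7R,8R,9R,10S,13E)-7-hydroxy-17-oxolabd-13-en-15-yl 32-[(tert-butyldiphenylsilyl)oxy]dotriacontanoate | C/C(=C\COC(=O)CCCCCCCCCCCCCCCCCCCCCCCCCCCCCCCO[Si](c1ccccc1)(c1ccccc1)C(C)(C)C)CC[C@@H]1[C@@H](C=O)[C@H](O)C[C@@H]2C(C)(C)CCC[C@@]12C | intermediate
20 | C7 methanesulfonate of 19 (not isolated) | C/C(=C\COC(=O)CCCCCCCCCCCCCCCCCCCCCCCCCCCCCCCO[Si](c1ccccc1)(c1ccccc1)C(C)(C)C)CC[C@@H]1[C@@H](C=O)[C@H](OS(C)(=O)=O)C[C@@H]2C(C)(C)CCC[C@@]12C | intermediate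
21 | (5R,9S,10R,13E)-17-oxolabda-7,13-dien-15-yl 32-[(tert-butyldiphenylsilyl)oxy]dotriacontanoate | C/C(=C\COC(=O)CCCCCCCCCCCCCCCCCCCCCCCCCCCCCCCO[Si](c1ccccc1)(c1ccccc1)C(C)(C)C)CC[C@@H]1C(C=O)=CC[C@@H]2C(C)(C)CCC[C@@]12C | intermediate
22 | (5R,9S,10R,13E)-17-hydroxylabda-7,13-dien-15-yl 32-[(tert-butyldiphenylsilyl)oxy]dotriacontanoate | C/C(=C\COC(=O)CCCCCCCCCCCCCCCCCCCCCCCCCCCCCCCO[Si](c1ccccc1)(c1ccccc1)C(C)(C)C)CC[C@@H]1C(CO)=CC[C@@H]2C(C)(C)CCC[C@@]12C | intermediate
23 | (5R,9S,10R,13E)-17-hydroxylabda-7,13-dien-15-yl 32-hydroxydotriacontanoate | C/C(=C\COC(=O)CCCCCCCCCCCCCCCCCCCCCCCCCCCCCCCO)CC[C@@H]1C(CO)=CC[C@@H]2C(C)(C)CCC[C@@]12C | target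

**Total step count:** 15
**Longest linear sequence:** 10 steps (steps 1–6, then 12–15); the acid/acceptor branch runs through 9 steps (7–11, then 12–15).

**Three steps most likely to fail**

Step 12.
- What may go wrong: the hindered C10 radical is quenched (net hydrogenation of 8), and the limiting, poorly soluble enal 18 is used up by conjugate reduction before C–C bond formation. Alternatively the enal is attacked on both faces at C9, so that epimers would have to be separated on a waxy compound.
- Fallback (order of assembly changed: ring B is built on a small acceptor and the acyl chain comes last): it sets out from 8.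
- Commercial geranyl acetate is converted by the cross metathesis of step 11 into (2E,6E)-3-methyl-8-oxoocta-2,6-dien-1-yl acetate F1. This is cheap enough to be used in threefold excess in the annulation with 8, which should give the 7-hydroxy-17-oxo acetate F2.
- Mesylation to the C7 mesylate F3 and elimination give the 17-oxolabda-7,13-dien-15-yl acetate F4, a small molecule on which C9 epimers should be separable by chromatography.
- K2CO3/MeOH frees (13E)-15-hydroxylabda-7,13-dien-17-al F5. Steglich esterification of F5 with acid 15 comes back to the route at 21.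

Step 5.
- What may go wrong: after protodesilylation the acid re-protonates the exocyclic alkene, so that the double bond migrates into the ring or the C10 cation is trapped by the ester as a γ-lactone.
- Fallback (another radical precursor, with no allylsilane and no acid step): it sets out from 3.
- Kumada–Corriu methylation (MeMgBr, Pd(PPh3)4) gives (1S)-2,4,4-trimethylcyclohex-2-en-1-ol F6.
- Johnson–Claisen rearrangement through the mixed ketene acetal F7 gives ethyl 2-[(1R)-2,6,6-trimethylcyclohex-2-en-1-yl]acetate F8, and DIBAL-H gives 2-[(1R)-2,6,6-trimethylcyclohex-2-en-1-yl]acetaldehyde F9.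
- HAT to C1 of the endocyclic C1=C10 alkene of F9 produces the same tertiary C10 radical. F9 therefore replaces 8 in step 12, in larger excess because its rate advantage over C13=C14 is smaller, and the route is rejoined at 19.

Step 9.
- What may go wrong: the chloromagnesium carboxylate precipitates from cold THF, and the Grignard reagent is lost by homocoupling and protonation before cross-coupling.
- Fallback (olefination and hydrogenation in place of sp3–sp3 coupling): it sets out from 9 and 12.
- Monosilylation of 9 (NaH, TBDPSCl) gives 16-[(tert-butyldiphenylsilyl)oxy]hexadecan-1-ol F10. Oxidation (TEMPO, PhI(OAc)2) gives 16-[(tert-butyldiphenylsilyl)oxy]hexadecanal F11.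
- Acid 12 and PPh3 give (15-carboxypentadecyl)triphenylphosphonium bromide F12, and NaHMDS (2 equiv) gives the carboxylate ylide F13.
- Wittig reaction with F11 gives (16Z)-32-[(tert-butyldiphenylsilyl)oxy]dotriacont-16-enoic acid F14. Hydrogenation (H2, Pd/C, EtOAc) comes back to the route at 15.

**Further compounds**
F1 | step 12 | (2E,6E)-3-methyl-8-oxoocta-2,6-dien-1-yl acetate | C/C(=C\COC(C)=O)CC/C=C/C=O
F2 | step 12 | (5R,7R,8R,9R,10S,13E)-7-hydroxy-17-oxolabd-13-en-15-yl acetate | C/C(=C\COC(C)=O)CC[C@@H]1[C@@H](C=O)[C@H](O)C[C@@H]2C(C)(C)CCC[C@@]12C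
F3 | step 12 | C7 methanesulfonate of F2 | C/C(=C\COC(C)=O)CC[C@@H]1[C@@H](C=O)[C@H](OS(C)(=O)=O)C[C@@H]2C(C)(C)CCC[C@@]12C
F4 | step 12 | (5R,9S,10R,13E)-17-oxolabda-7,13-dien-15-yl acetate | C/C(=C\COC(C)=O)CC[C@@H]1C(C=O)=CC[C@@H]2C(C)(C)CCC[C@@]12C
F5 | step 12 | (5R,9S,10R,13E)-15-hydroxylabda-7,13-dien-17-al | C/C(=C\CO)CC[C@@H]1C(C=O)=CC[C@@H]2C(C)(C)CCC[C@@]12C
F6 | step 5 | (1S)-2,4,4-trimethylcyclohex-2-en-1-ol | O[C@H]1CCC(C)(C)C=C1C
F7 | step 5 | mixed ketene acetal of F6 (1-ethoxyvinyl ether) | C=C(OCC)O[C@H]1CCC(C)(C)C=C1C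
F8 | step 5 | ethyl 2-[(1R)-2,6,6-trimethylcyclohex-2-en-1-yl]acetate | CCOC(=O)C[C@@H]1C(C)(C)CCC=C1C
F9 | step 5 | 2-[(1R)-2,6,6-trimethylcyclohex-2-en-1-yl]acetaldehyde | O=CC[C@@H]1C(C)(C)CCC=C1C
F10 | step 9 | 16-[(tert-butyldiphenylsilyl)oxy]hexadecan-1-ol | OCCCCCCCCCCCCCCCCO[Si](c1ccccc1)(c1ccccc1)C(C)(C)C
F11 | step 9 | 16-[(tert-butyldiphenylsilyl)oxy]hexadecanal | O=CCCCCCCCCCCCCCCCO[Si](c1ccccc1)(c1ccccc1)C(C)(C)C
F12 | step 9 | (15-carboxypentadecyl)triphenylphosphonium bromide | OC(=O)CCCCCCCCCCCCCCC[P+](c1ccccc1)(c1ccccc1)c1ccccc1.[Br-]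
F13 | step 9 | sodium 16-(triphenylphosphoranylidene)hexadecanoate (ylide) | [Na+].[O-]C(=O)CCCCCCCCCCCCCC[CH-][P+](c1ccccc1)(c1ccccc1)c1ccccc1
F14 | step 9 | (16Z)-32-[(tert-butyldiphenylsilyl)oxy]dotriacont-16-enoic acid | OC(=O)CCCCCCCCCCCCCC/C=C\CCCCCCCCCCCCCCCO[Si](c1ccccc1)(c1ccccc1)C(C)(C)C
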